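**Retrosynthetic overview**
1. Tenellic acid B (17) ⇐ diaryl ether 15: CO2H installed between OMe and OAr by ortho-lithiation/CO2, then TBS, MOM and acetal removed by acid in the same pot.
2. 15 ⇐ phenol 14 (O-methylation). Ring A of 14 ⇐ light-driven Wolff/[2+2]/4π/6π benzannulation of diazo enone 6 with aryl ethynyl ether 11, which already carries ring B and the ether oxygen.
3. 6 ⇐ methyl L-leucate 1 (silylation, one-pot DIBAL/HWE, diazo transfer). The single stereocentre is bought, its C–O bond is never broken, and the ester carbon becomes C3 of ring A.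
4. 11 ⇐ 2,3-dihydroxy-5-methylbenzaldehyde 7 (3-O-MOM, dichlorovinyl ether, acetal, n-BuLi).
5. Ring order: ring B is bought intact; ring A is the only ring made (step 8, through a transient cyclobutenone).

Assumption: methyl (S)-2-hydroxy-4-methylpentanoate (methyl L-leucate, from L-leucine) and 2,3-dihydroxy-5-methylbenzaldehyde are purchased as such.

The target stereocentre is (S), the same descriptor and spatial arrangement as L-leucic acid with CO2H replaced by the aryl carbon.

**Route**

Step 1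
Reactants: 1 methyl (S)-2-hydroxy-4-methylpentanoate
Product: 2 methyl (S)-2-[(tert-butyldimethylsilyl)oxy]-4-methylpentanoate
Conditions: TBSCl, imidazole, DMF, 0 °C → rt
Reagents that add atoms: tert-butyldimethylsilyl chloride, CC(C)(C)[Si](C)(C)Cl
Why: Imidazole-promoted O-silylation of the α-hydroxy ester; the bought stereocentre is not involved.

Step 2
Reactants: 2 methyl (S)-2-[(tert-butyldimethylsilyl)oxy]-4-methylpentanoate
Product: 4 (S,E)-5-[(tert-butyldimethylsilyl)oxy]-7-methyloct-3-en-2-one, via α-silyloxy aldehyde 3 (not isolated)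
Conditions: DIBAL-H (1.05 equiv), CH2Cl2, –78 °C; then (MeO)2P(O)CH2C(O)CH3/NaH (premixed in THF), –78 °C → rt
Reagents that add atoms: dimethyl (2-oxopropyl)phosphonate, COP(=O)(CC(C)=O)OC
Why: One-pot ester half-reduction/Horner–Wadsworth–Emmons olefination: the aluminium hemiacetal releases aldehyde 3 only as the stabilised phosphonate anion consumes it, so the epimerisable aldehyde never accumulates and the E-enone forms with the stereocentre intact.

Step 3
Reactants: 4 (S,E)-5-[(tert-butyldimethylsilyl)oxy]-7-methyloct-3-en-2-one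
Product: 6 (S,E)-5-[(tert-butyldimethylsilyl)oxy]-1-diazo-7-methyloct-3-en-2-one, via trifluoroacetyl enone 5 (not isolated)
Conditions: LiHMDS, THF, –78 °C; CF3CO2CH2CF3; then p-ABSA, Et3N, H2O (1 equiv), MeCN, rt
Reagents that add atoms: 4-acetamidobenzenesulfonyl azide, CC(=O)Nc1ccc(cc1)S(=O)(=O)N=[N+]=[N-]; 2,2,2-trifluoroethyl trifluoroacetate, O=C(OCC(F)(F)F)C(F)(F)F (its CF3CO group is carried only in 5)
Why: Detrifluoroacetylative diazo transfer (Regitz-type): the kinetic α′-enolate is trifluoroacetylated, then the sulfonyl azide delivers N2 with loss of the CF3CO group; the γ-stereocentre is not deprotonated at –78 °C.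

Step 4
Reactants: 7 2,3-dihydroxy-5-methylbenzaldehyde
Product: 8 2-hydroxy-3-(methoxymethoxy)-5-methylbenzaldehyde
Conditions: NaH (2.2 equiv), DMF, 0 °C; MOMCl (1.0 equiv), 0 °C → rt; aq. NH4Cl
Reagents that add atoms: chloromethyl methyl ether, COCCl
Why: Williamson O-alkylation of the catechol dianion: the 3-phenoxide is not stabilised by the formyl group, is the more nucleophilic oxygen and is alkylated selectively.

Step 5
Reactants: 8 2-hydroxy-3-(methoxymethoxy)-5-methylbenzaldehyde
Product: 9 2-{[(E)-1,2-dichlorovinyl]oxy}-3-(methoxymethoxy)-5-methylbenzaldehyde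
Conditions: Cl2C=CHCl (1.5 equiv), K2CO3, DMF, 70 °C
Reagents that add atoms: trichloroethylene, ClC=C(Cl)Cl
Why: First half of the Greene ynol-ether synthesis: base converts trichloroethylene into dichloroacetylene, to which the phenoxide adds anti to give the (E)-1,2-dichlorovinyl ether.

Step 6
Reactants: 9 2-{[(E)-1,2-dichlorovinyl]oxy}-3-(methoxymethoxy)-5-methylbenzaldehyde
Product: 10 2-{[(E)-1,2-dichlorovinyl]oxy}-1-(dimethoxymethyl)-3-(methoxymethoxy)-5-methylbenzene
Conditions: HC(OMe)3, MeOH, PPTS (cat.), rt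
Reagents that add atoms: trimethyl orthoformate, COC(OC)OC; methanol, CO
Why: Acid-catalysed acetalisation with orthoformate as water scavenger; PPTS is too weak to cleave the phenolic MOM ether or the electron-poor dichlorovinyl ether.

Step 7
Reactants: 10 2-{[(E)-1,2-dichlorovinyl]oxy}-1-(dimethoxymethyl)-3-(methoxymethoxy)-5-methylbenzene
Product: 11 1-(dimethoxymethyl)-2-(ethynyloxy)-3-(methoxymethoxy)-5-methylbenzene
Conditions: n-BuLi (2.3 equiv), THF, –78 → –40 °C; MeOH, –78 °C; used at once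
Reagents that add atoms: none
Why: Second half of the Greene ynol-ether synthesis: dehydrochlorination to the chloroalkyne, Cl–Li exchange to the lithium acetylide and protonation; acetal and MOM ether are inert to n-BuLi at –78 °C.

Step 8
Reactants: 6 (S,E)-5-[(tert-butyldimethylsilyl)oxy]-1-diazo-7-methyloct-3-en-2-one; 11 1-(dimethoxymethyl)-2-(ethynyloxy)-3-(methoxymethoxy)-5-methylbenzene (1.3 equiv)
Product: 14 2-[(S)-1-[(tert-butyldimethylsilyl)oxy]-3-methylbutyl]-5-[2-(dimethoxymethyl)-6-(methoxymethoxy)-4-methylphenoxy]phenol, via vinylketene 12 (not isolated), via aryloxycyclobutenone 13 (not isolated)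
Conditions: hν (365 nm LED, FEP-tube flow), ClCH2CH2Cl (0.05 M), rt; then 80 °C
Reagents that add atoms: none
Why: Proposed new method: a photochemical Wolff benzannulation in which an aryl ethynyl ether is the ketenophile, so the diaryl ether oxygen arrives on the alkyne and ring A is built onto it. Photo-Wolff rearrangement of 6 (alkenyl shift) gives vinylketene 12; the nucleophilic terminal carbon of 11 attacks the ketene carbonyl in a regioselective [2+2] to give 13; 4π-opening, 6π-closure and tautomerisation give the phenol with OH ortho to the side chain and OAr para to it. The two ortho substituents twist the aryl ring of 11, so its oxygen lone pair feeds the alkyne and the ynol ether behaves like an alkoxyacetylene. The closest known reaction is the Danheiser photochemical benzannulation of α′-diazo enones with alkoxy- and siloxyalkynes and ynamides; aryloxyacetylenes have not been shown there. The silyloxy stereocentre is a spectator throughout.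

Step 9
Reactants: 14 2-[(S)-1-[(tert-butyldimethylsilyl)oxy]-3-methylbutyl]-5-[2-(dimethoxymethyl)-6-(methoxymethoxy)-4-methylphenoxy]phenol
Product: 15 tert-butyl{(S)-1-[4-(2-(dimethoxymethyl)-6-(methoxymethoxy)-4-methylphenoxy)-2-methoxyphenyl]-3-methylbutoxy}dimethylsilane
Conditions: MeI, K2CO3, acetone, 50 °C
Reagents that add atoms: iodomethane, CI
Why: Williamson methylation of the only free phenol; nothing else in 14 is base-sensitive.

Step 10
Reactants: 15 tert-butyl{(S)-1-[4-(2-(dimethoxymethyl)-6-(methoxymethoxy)-4-methylphenoxy)-2-methoxyphenyl]-3-methylbutoxy}dimethylsilane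
Product: 17 tenellic acid B, via protected carboxylic acid 16 (not isolated)
Conditions: n-BuLi, TMEDA, THF, –20 → 0 °C; CO2 (g), –78 °C → rt; then 3 M aq. HCl, THF, rt
Reagents that add atoms: carbon dioxide, O=C=O; water, O
Why: Directed ortho-metalation at the doubly activated site between OMe and OAr (as in 2,4-dimethoxytoluene → 2,6-dimethoxy-3-methylbenzoic acid) and CO2 trapping give 16, and the prolonged acidic work-up hydrolyses acetal, MOM and TBS groups; only Si–O and acetal bonds are cleaved, so the stereocentre's C–O bond stays intact.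

**Compound list**
1 | methyl (S)-2-hydroxy-4-methylpentanoate | COC(=O)[C@@H](O)CC(C)C | starting material
2 | methyl (S)-2-[(tert-butyldimethylsilyl)oxy]-4-methylpentanoate | COC(=O)[C@@H](O[Si](C)(C)C(C)(C)C)CC(C)C | intermediate
3 | (S)-2-[(tert-butyldimethylsilyl)oxy]-4-methylpentanal | O=C[C@@H](O[Si](C)(C)C(C)(C)C)CC(C)C | intermediate (not isolated)
4 | (S,E)-5-[(tert-butyldimethylsilyl)oxy]-7-methyloct-3-en-2-one | CC(=O)/C=C/[C@@H](O[Si](C)(C)C(C)(C)C)CC(C)C | intermediate
5 | (S,E)-7-[(tert-butyldimethylsilyl)oxy]-1,1,1-trifluoro-9-methyldec-5-ene-2,4-dione | O=C(CC(=O)/C=C/[C@@H](O[Si](C)(C)C(C)(C)C)CC(C)C)C(F)(F)F | intermediate (not isolated)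
6 | (S,E)-5-[(tert-butyldimethylsilyl)oxy]-1-diazo-7-methyloct-3-en-2-one | [N-]=[N+]=CC(=O)/C=C/[C@@H](O[Si](C)(C)C(C)(C)C)CC(C)C | intermediate
7 | 2,3-dihydroxy-5-methylbenzaldehyde | Cc1cc(O)c(O)c(C=O)c1 | starting material
8 | 2-hydroxy-3-(methoxymethoxy)-5-methylbenzaldehyde | COCOc1cc(C)cc(C=O)c1O | intermediate
9 | 2-{[(E)-1,2-dichlorovinyl]oxy}-3-(methoxymethoxy)-5-methylbenzaldehyde | COCOc1cc(C)cc(C=O)c1O/C(Cl)=C\Cl | intermediate
10 | 2-{[(E)-1,2-dichlorovinyl]oxy}-1-(dimethoxymethyl)-3-(methoxymethoxy)-5-methylbenzene | COCOc1cc(C)cc(C(OC)OC)c1O/C(Cl)=C\Cl | intermediate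
11 | 1-(dimethoxymethyl)-2-(ethynyloxy)-3-(methoxymethoxy)-5-methylbenzene | COCOc1cc(C)cc(C(OC)OC)c1OC#C | intermediate
12 | (S,E)-5-[(tert-butyldimethylsilyl)oxy]-7-methylocta-1,3-dien-1-one (vinylketene) | O=C=C/C=C/[C@@H](O[Si](C)(C)C(C)(C)C)CC(C)C | intermediate (not isolated)
13 | 3-[2-(dimethoxymethyl)-6-(methoxymethoxy)-4-methylphenoxy]-4-[(S,E)-3-[(tert-butyldimethylsilyl)oxy]-5-methylhex-1-enyl]cyclobut-2-en-1-one (C4 epimers) | O=C1C=C(Oc2c(OCOC)cc(C)cc2C(OC)OC)C1/C=C/[C@@H](O[Si](C)(C)C(C)(C)C)CC(C)C | intermediate (not isolated)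
14 | 2-[(S)-1-[(tert-butyldimethylsilyl)oxy]-3-methylbutyl]-5-[2-(dimethoxymethyl)-6-(methoxymethoxy)-4-methylphenoxy]phenol | Oc1cc(Oc2c(OCOC)cc(C)cc2C(OC)OC)ccc1[C@@H](O[Si](C)(C)C(C)(C)C)CC(C)C | intermediate
15 | tert-butyl{(S)-1-[4-(2-(dimethoxymethyl)-6-(methoxymethoxy)-4-methylphenoxy)-2-methoxyphenyl]-3-methylbutoxy}dimethylsilane | COc1cc(Oc2c(OCOC)cc(C)cc2C(OC)OC)ccc1[C@@H](O[Si](C)(C)C(C)(C)C)CC(C)C | intermediate
16 | 3-[(S)-1-[(tert-butyldimethylsilyl)oxy]-3-methylbutyl]-6-[2-(dimethoxymethyl)-6-(methoxymethoxy)-4-methylphenoxy]-2-methoxybenzoic acid (formed as its lithium salt) | COc1c([C@@H](O[Si](C)(C)C(C)(C)C)CC(C)C)ccc(Oc2c(OCOC)cc(C)cc2C(OC)OC)c1C(=O)O | intermediate (not isolated)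
17 | tenellic acid B, 6-(2-formyl-6-hydroxy-4-methylphenoxy)-3-[(S)-1-hydroxy-3-methylbutyl]-2-methoxybenzoic acid | COc1c([C@@H](O)CC(C)C)ccc(Oc2c(O)cc(C)cc2C=O)c1C(=O)O | target

**Step count and risks**

Total step count: 10. Longest linear sequence: 7 (steps 4–10, from 7).

Three steps most likely to fail:

Step 8 (the new benzannulation; the aryl ethynyl ether may be too weak a ketenophile or may polymerise). The fallback uses only known chemistry, sets out from 6 and comes back at 15. Benzyl alcohol is converted by the trichloroethylene/KH method into benzyl (E)-1,2-dichlorovinyl ether F1 and with n-BuLi into benzyl ethynyl ether F2, an alkoxyacetylene of the classical ketenophile class for this benzannulation. Irradiation of 6 with it, then warming, gives 5-(benzyloxy)-2-[(S)-1-[(tert-butyldimethylsilyl)oxy]-3-methylbutyl]phenol F3. Methylation (MeI, K2CO3) gives {(S)-1-[4-(benzyloxy)-2-methoxyphenyl]-3-methylbutoxy}(tert-butyl)dimethylsilane F4, and hydrogenolysis (H2, Pd/C, EtOAc) gives 4-[(S)-1-[(tert-butyldimethylsilyl)oxy]-3-methylbutyl]-3-methoxyphenol F5. Phenol 8 is turned with Tf2O/pyridine into 2-formyl-6-(methoxymethoxy)-4-methylphenyl trifluoromethanesulfonate F6. Palladium-catalysed C–O coupling of the two (Pd(OAc)2, t-BuXPhos, K3PO4, toluene, 100 °C) gives 2-{4-[(S)-1-[(tert-butyldimethylsilyl)oxy]-3-methylbutyl]-3-methoxyphenoxy}-3-(methoxymethoxy)-5-methylbenzaldehyde F7, which is acetalised as in step 6 to give 15.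

Step 10 (the MOM ether on ring B may direct lithiation to its own ring, or the benzylic silyloxy C–H may be metalated). The fallback sets out from 14 and comes back at 16, which is then isolated and treated with the aqueous HCl stage of step 10. Phenol-directed magnesium-mediated ortho-formylation (MgCl2, Et3N, paraformaldehyde, MeCN, 80 °C), for which the only free ortho position is the desired one, gives 3-[(S)-1-[(tert-butyldimethylsilyl)oxy]-3-methylbutyl]-6-[2-(dimethoxymethyl)-6-(methoxymethoxy)-4-methylphenoxy]-2-hydroxybenzaldehyde F8. Methylation (MeI, K2CO3) gives the corresponding 2-methoxybenzaldehyde F9, and Pinnick oxidation at pH about 6 (NaClO2, phosphate buffer, 2-methyl-2-butene, t-BuOH/H2O) gives 16.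

Step 4 (mono-alkylation of the catechol may give the 2-O or bis-alkylated product). The fallback sets out from 7 and comes back at 8. Exhaustive protection (MOMCl, i-Pr2NEt, CH2Cl2) gives 2,3-bis(methoxymethoxy)-5-methylbenzaldehyde F10, and chelation-assisted cleavage of the MOM group ortho to the formyl group (MgBr2·OEt2, Et2O/CH2Cl2, 0 °C) gives 8.

**Further compounds**
F1 | step 8 | benzyl (E)-1,2-dichlorovinyl ether | Cl/C=C(/Cl)OCc1ccccc1
F2 | step 8 | benzyl ethynyl ether | C#COCc1ccccc1
F3 | step 8 | 5-(benzyloxy)-2-[(S)-1-[(tert-butyldimethylsilyl)oxy]-3-methylbutyl]phenol | Oc1cc(OCc2ccccc2)ccc1[C@@H](O[Si](C)(C)C(C)(C)C)CC(C)C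
F4 | step 8 | {(S)-1-[4-(benzyloxy)-2-methoxyphenyl]-3-methylbutoxy}(tert-butyl)dimethylsilane | COc1cc(OCc2ccccc2)ccc1[C@@H](O[Si](C)(C)C(C)(C)C)CC(C)C
F5 | step 8 | 4-[(S)-1-[(tert-butyldimethylsilyl)oxy]-3-methylbutyl]-3-methoxyphenol | COc1cc(O)ccc1[C@@H](O[Si](C)(C)C(C)(C)C)CC(C)C
F6 | step 8 | 2-formyl-6-(methoxymethoxy)-4-methylphenyl trifluoromethanesulfonate | COCOc1cc(C)cc(C=O)c1OS(=O)(=O)C(F)(F)F
F7 | step 8 | 2-{4-[(S)-1-[(tert-butyldimethylsilyl)oxy]-3-methylbutyl]-3-methoxyphenoxy}-3-(methoxymethoxy)-5-methylbenzaldehyde | COCOc1cc(C)cc(C=O)c1Oc1ccc([C@@H](O[Si](C)(C)C(C)(C)C)CC(C)C)c(OC)c1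
F8 | step 10 | 3-[(S)-1-[(tert-butyldimethylsilyl)oxy]-3-methylbutyl]-6-[2-(dimethoxymethyl)-6-(methoxymethoxy)-4-methylphenoxy]-2-hydroxybenzaldehyde | O=Cc1c(O)c([C@@H](O[Si](C)(C)C(C)(C)C)CC(C)C)ccc1Oc1c(OCOC)cc(C)cc1C(OC)OC
F9 | step 10 | 3-[(S)-1-[(tert-butyldimethylsilyl)oxy]-3-methylbutyl]-6-[2-(dimethoxymethyl)-6-(methoxymethoxy)-4-methylphenoxy]-2-methoxybenzaldehyde | COc1c([C@@H](O[Si](C)(C)C(C)(C)C)CC(C)C)ccc(Oc2c(OCOC)cc(C)cc2C(OC)OC)c1C=O
F10 | step 4 | 2,3-bis(methoxymethoxy)-5-methylbenzaldehyde | COCOc1cc(C)cc(C=O)c1OCOC
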